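The central C3–C3' bond of the biindole is read as the C–C bond of a 1,2-diketone. C3 and C3' are neighbours, each is bonded to a benzo-ring carbon (C3a, C3a'), and C2 and C2' are the nitrogen-bound carbons flanking them; this is the feature exploited. One acid treatment of an acyclic bis(N-aryl-N-trifluoroacetyl-aminomethyl) diketone forms C3–C3a and C3'–C3a', closes both pyrrole rings and aromatises them with loss of two molecules of water. The substrate already carries all four benzo-ring bromines and comes in two steps from 3,4-dibromoaniline. Deacylation and bromination at C2 and C2' complete the hexabromide.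

Key step: step 3

Assumption: the target is written without a stereodescriptor, so the C3–C3' axis is treated as configurationally undefined and no atropselective step is planned.

Design remarks
- Atom mapping: aniline C1 becomes C7a, C6 (para to the 3-bromine) becomes C3a, and the 3- and 4-bromines end at C6 and C5.
- Trifluoroacetyl stays on both nitrogens through the acid step.
  - It blocks amine–dione condensation and the aniline migration that scrambles 2- and 3-substitution.
  - It is the least basic carbonyl present and its oxygen is a poor nucleophile, so amide protonation and oxazolium formation should not compete.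
  - Carbamates would close to oxazolones, and N-aryl sulfonamides tend to lose or shift the sulfonyl group in hot strong acid.
- A medium of intermediate acidity is chosen. It activates the dione, whereas a superacid would also protonate the amide and switch the ring off.
- The bromodione never meets a base stronger than the anilide anion.
- The acid-sensitive C2–Br bonds are made last.

Step 1
Reactants: 1 3,4-dibromoaniline; 2 trifluoroacetic anhydride
Product: 3 N-(3,4-dibromophenyl)-2,2,2-trifluoroacetamide
Conditions: (CF3CO)2O (1.2 equiv), CH2Cl2, 0 °C → rt
Reagents that add atoms: trifluoroacetic anhydride (compound 2), O=C(OC(=O)C(F)(F)F)C(F)(F)F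
Why: Nucleophilic acyl substitution (N-trifluoroacetylation): even this weakly basic aniline is acylated rapidly by the very electrophilic anhydride, the aryl bromides are inert, and the acidic N–H that results sets up the next step.

Step 2
Reactants: 3 N-(3,4-dibromophenyl)-2,2,2-trifluoroacetamide (2.05 equiv); 4 1,4-dibromobutane-2,3-dione (1 equiv)
Product: 7 N,N'-(2,3-dioxobutane-1,4-diyl)bis[N-(3,4-dibromophenyl)-2,2,2-trifluoroacetamide], via sodium anilide 5 (not isolated), via monoalkylated bromodione 6 (not isolated)
Conditions: 3, NaH (2.0 equiv), THF–DMF 4:1, 0 °C; then added slowly to 4, THF, −30 °C → rt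
Reagents that add atoms: none
Why: Twofold SN2 N-alkylation of an amide anion by an α-bromo ketone (Gabriel-type alkylation): the anilide anion is about as weakly basic as phthalimide anion, no hydride is left because 3 is in slight excess, slow addition to the cold, carbonyl-activated bromide should let displacement outrun enolisation of the dione, and the soft carbon electrophile directs attack to nitrogen rather than oxygen.

Step 3
Reactants: 7 N,N'-(2,3-dioxobutane-1,4-diyl)bis[N-(3,4-dibromophenyl)-2,2,2-trifluoroacetamide]
Product: 11 5,5',6,6'-tetrabromo-1,1'-bis(trifluoroacetyl)-3,3'-biindole, via first carbinol 8 (not isolated), via mono-indole ketone 9 (not isolated), via second carbinol 10 (not isolated)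
Conditions: P2O5/MeSO3H (1:10 w/w), 0.02 M, 40 → 80 °C; poured on ice, solid collected
Reagents that add atoms: none
Why: Proposed new method: one ketone of 7, made more electrophilic by its carbonyl neighbour, is protonated and attacked by the ring carbon ortho to nitrogen and para to the 3-bromine (intramolecular Friedel–Crafts hydroxyalkylation) to give carbinol 8, which loses water across C2–C3 to the N-acylindole 9, and the remaining ketone, kept electrophilic because the trifluoroacetyl group holds back the indole nitrogen lone pair, is closed by the second arene through carbinol 10 in the same way. The closest known reaction type is the modified Bischler indole synthesis, the acid cyclodehydration of N-acyl α-anilino ketones and acetals to indoles, together with the cyclodehydration of α-aryloxy ketones to benzofurans in P2O5/MeSO3H; untested are the twofold use on a 1,2-dione and a ring this electron-poor. Each pyrrole ring closes in a 5-exo-trig mode at the carbonyl carbon with the arene C=C inside the forming ring (enolendo geometry, as in every Bischler closure), making C3–C3a and then C3'–C3a'. The carbinol carbons of 8 and 10 form without control and are erased by dehydration, so the product holds no stereocentre. Ring-position selectivity (5,6- not 4,5-dibromo) is secured by the substrate, since the other ortho carbon is wedged between nitrogen and bromine and closure there would press that bromine against the C3 substituent. Carbonyl selectivity (near ketone and five-membered ring, not far ketone and six-membered ring) rests on the shorter tether and on the fact that only the five-ring carbinol can leave the equilibrium by a simple 1,2-elimination to an aromatic ring, while the trifluoroacetyl groups prevent amine–dione condensation, aniline migration and oxazolium formation and P2O5 binds the water that would hydrolyse them.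

Step 4
Reactants: 11 5,5',6,6'-tetrabromo-1,1'-bis(trifluoroacetyl)-3,3'-biindole
Product: 13 5,5',6,6'-tetrabromo-1H,1'H-3,3'-biindole, via mono-deacylated biindole 12 (not isolated)
Conditions: K2CO3 (0.2 equiv), MeOH–THF 1:1, rt
Reagents that add atoms: none
Why: Base-catalysed methanolysis (acyl transfer to methoxide): an N-trifluoroacetylindole is an activated amide with an indolide leaving group and is cleaved at room temperature, where aryl C–Br bonds and the biindole core are untouched.

Step 5
Reactants: 13 5,5',6,6'-tetrabromo-1H,1'H-3,3'-biindole
Product: 15 2,2',5,5',6,6'-hexabromo-1H,1'H-3,3'-biindole, via pentabromide 14 (not isolated)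
Conditions: NBS (2.05 equiv), dry THF, −20 → 0 °C, dark
Reagents that add atoms: N-bromosuccinimide, O=C1CCC(=O)N1Br
Why: Electrophilic aromatic bromination of a 3-substituted indole at C2 with NBS: C3 and C3' are blocked, each benzo ring is deactivated by two bromines, and attack at C2 gives a cation at C3 that the neighbouring indole stabilises, so the two C2–H bonds are the only reactive sites and two equivalents should stop at the hexabromide.

Compound list
1 | 3,4-dibromoaniline | Nc1ccc(Br)c(Br)c1 | starting material
2 | trifluoroacetic anhydride | O=C(OC(=O)C(F)(F)F)C(F)(F)F | starting material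
3 | N-(3,4-dibromophenyl)-2,2,2-trifluoroacetamide | O=C(Nc1ccc(Br)c(Br)c1)C(F)(F)F | intermediate
4 | 1,4-dibromobutane-2,3-dione | O=C(CBr)C(=O)CBr | starting material
5 | sodium salt of 3, N-deprotonated (not isolated) | [Na+].O=C([N-]c1ccc(Br)c(Br)c1)C(F)(F)F | intermediate
6 | N-(4-bromo-2,3-dioxobutyl)-N-(3,4-dibromophenyl)-2,2,2-trifluoroacetamide (not isolated) | O=C(CBr)C(=O)CN(C(=O)C(F)(F)F)c1ccc(Br)c(Br)c1 | intermediate
7 | N,N'-(2,3-dioxobutane-1,4-diyl)bis[N-(3,4-dibromophenyl)-2,2,2-trifluoroacetamide] | O=C(CN(C(=O)C(F)(F)F)c1ccc(Br)c(Br)c1)C(=O)CN(C(=O)C(F)(F)F)c1ccc(Br)c(Br)c1 | intermediate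
8 | N-{2-[5,6-dibromo-3-hydroxy-1-(trifluoroacetyl)-2,3-dihydro-1H-indol-3-yl]-2-oxoethyl}-N-(3,4-dibromophenyl)-2,2,2-trifluoroacetamide, racemic (not isolated) | OC1(C(=O)CN(C(=O)C(F)(F)F)c2ccc(Br)c(Br)c2)CN(C(=O)C(F)(F)F)c2cc(Br)c(Br)cc21 | intermediate
9 | N-{2-[5,6-dibromo-1-(trifluoroacetyl)-1H-indol-3-yl]-2-oxoethyl}-N-(3,4-dibromophenyl)-2,2,2-trifluoroacetamide (not isolated) | O=C(CN(C(=O)C(F)(F)F)c1ccc(Br)c(Br)c1)c1cn(C(=O)C(F)(F)F)c2cc(Br)c(Br)cc12 | intermediate
10 | 5,5',6,6'-tetrabromo-1,1'-bis(trifluoroacetyl)-2,3-dihydro-1H,1'H-[3,3'-biindol]-3-ol, racemic (not isolated) | OC1(c2cn(C(=O)C(F)(F)F)c3cc(Br)c(Br)cc23)CN(C(=O)C(F)(F)F)c2cc(Br)c(Br)cc21 | intermediate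
11 | 5,5',6,6'-tetrabromo-1,1'-bis(trifluoroacetyl)-3,3'-biindole | O=C(n1cc(-c2cn(C(=O)C(F)(F)F)c3cc(Br)c(Br)cc23)c2cc(Br)c(Br)cc21)C(F)(F)F | intermediate
12 | 5,5',6,6'-tetrabromo-1-(trifluoroacetyl)-1H,1'H-3,3'-biindole (not isolated) | O=C(n1cc(-c2c[nH]c3cc(Br)c(Br)cc23)c2cc(Br)c(Br)cc21)C(F)(F)F | intermediate
13 | 5,5',6,6'-tetrabromo-1H,1'H-3,3'-biindole | Brc1cc2[nH]cc(-c3c[nH]c4cc(Br)c(Br)cc34)c2cc1Br | intermediate
14 | 2,5,5',6,6'-pentabromo-1H,1'H-3,3'-biindole (not isolated) | Brc1cc2[nH]c(Br)c(-c3c[nH]c4cc(Br)c(Br)cc34)c2cc1Br | intermediate
15 | 2,2',5,5',6,6'-hexabromo-1H,1'H-3,3'-biindole | Brc1cc2[nH]c(Br)c(-c3c(Br)[nH]c4cc(Br)c(Br)cc34)c2cc1Br | target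

Total steps: 5. Longest linear sequence: 5 steps (1 → 3 → 7 → 11 → 13 → 15).

Steps most likely to fail

Step 3.
- The ring carbons ortho to nitrogen are weakened by two bromines and an N-acyl group and may attack too slowly. The sequence could then stall after the first closure, where the second ketone is conjugated with an indole.
- Closure may also take place on the far carbonyl through a six-membered transition state.
- At the temperature needed the dione may self-condense, the N-acyl groups may be lost, or bromine may migrate.

The fallback uses known chemistry and makes the C3–C3' bond by coupling two finished indoles. It sets out from 1. Ortho-selective Sugasawa acylation (BCl3, AlCl3, ClCH2CN, ClCH2CH2Cl, reflux, then aqueous HCl) at the free position para to bromine should give 1-(2-amino-4,5-dibromophenyl)-2-chloroethan-1-one F1. NaBH4 in aqueous dioxane at reflux reduces the ketone, and the amino alcohol closes and dehydrates to 5,6-dibromo-1H-indole F2. Oxidative C3–H/C3–H homocoupling with catalytic Pd(OCOCF3)2 and Cu(OAc)2 in DMSO at room temperature then joins two molecules. The oxidising medium keeps zerovalent palladium from building up and inserting into C–Br. The fallback comes back to the route at 13.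

Step 2.
- The bromodione, or the first-formed product at its acidic CH2 beside the dione, may be deprotonated and then self-condense or be C-alkylated.
- The ambident anion may react through oxygen.
- The anion may add to the very electrophilic carbonyl groups.

The fallback forms both C–N bonds on a four-carbon unit without carbonyl groups and introduces the dione afterwards. It sets out from 3. K2CO3 and 1,4-dichlorobut-2-yne (0.5 equiv) in DMF at room temperature should give N,N'-(but-2-yne-1,4-diyl)bis[N-(3,4-dibromophenyl)-2,2,2-trifluoroacetamide] F3 by plain propargylic SN2 alkylation. The internal alkyne is then oxidised to the 1,2-dione with catalytic RuCl3 and NaIO4 in EtOAc–MeCN–H2O at 0 °C → rt, a known alkyne-to-diketone oxidation that the electron-poor arenes and the amides should survive. The fallback comes back to the route at 7.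

Step 5.
- The electron-rich bis-enamine core may be over-oxidised.
- A bromoindolenine intermediate may be captured by traces of water, which diverts material to the oxindole oxidation level.
- The second bromination may stay incomplete because of poor solubility.

The fallback replaces electrophilic substitution by deoxygenative bromination. It sets out from 13. DMSO and concentrated HCl in AcOH at room temperature, the known oxidation of 3-substituted indoles to oxindoles, should give 5,5',6,6'-tetrabromo-[3,3'-biindoline]-2,2'-dione F4 as a mixture of diastereomers whose C3 centres are erased next. POBr3 in ClCH2CH2Cl at reflux under nitrogen then converts each lactam into the 2-bromoindole by O-phosphorylation, substitution by bromide and tautomerisation. The fallback comes back to the route at 15.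

Further compounds
F1 | step 3 | 1-(2-amino-4,5-dibromophenyl)-2-chloroethan-1-one | Nc1cc(Br)c(Br)cc1C(=O)CCl
F2 | step 3 | 5,6-dibromo-1H-indole | Brc1cc2cc[nH]c2cc1Br
F3 | step 2 | N,N'-(but-2-yne-1,4-diyl)bis[N-(3,4-dibromophenyl)-2,2,2-trifluoroacetamide] | O=C(N(CC#CCN(C(=O)C(F)(F)F)c1ccc(Br)c(Br)c1)c1ccc(Br)c(Br)c1)C(F)(F)F
F4 | step 5 | 5,5',6,6'-tetrabromo-[3,3'-biindoline]-2,2'-dione (meso and racemic forms, mixture) | O=C1Nc2cc(Br)c(Br)cc2C1C1C(=O)Nc2cc(Br)c(Br)cc21
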